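The ten-membered ring carries two E alkenes, C1=C2 and C6=C7, in a 1,6 relationship, so a transannular C1–C6 bond maps it onto a trans-decalin (ring A: C1–C6; ring B: C1, C6–C10) with C2 and C7 flanking the fusion. The route builds this bicycle from an (R)-configured enedione, sets C5, C8 and C9 on it, and then cuts C1–C6: hydroboration of the C6=C7 octalin gives a C7-borane C2-mesylate, and methoxide triggers a Grob-type fragmentation that releases the ring and both E alkenes in one operation. Both silyl ethers of the precursor are triethylsilyl, so one fluoride treatment removes them together.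

Key step: step 11

Remark: atom numbers C1–C10 are those of the ten-membered ring (C1 ring methyl, C5 carbinol, C8 isopropyl, C9 ester) and coincide with bicyclo[4.4.0]decane numbering in all bicyclic compounds; β is the face of the C1 methyl group, α the opposite face. Isopropylzinc bromide (THF solution) and 4-acetoxybenzoyl chloride are taken as commercial.

Step 1
Reactants: 1 (R)-8a-methyl-3,4,8,8a-tetrahydronaphthalene-1,6(2H,7H)-dione; 2 diethoxymethane
Product: 3 1β-methyl-5-methylenebicyclo[4.4.0]dec-6-ene-2,8-dione
Conditions: CH2(OEt)2, POCl3, NaOAc, CHCl3, reflux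
Reagents that add atoms: diethoxymethane (2), CCOCOCC
Why: Acid-promoted γ-selective alkoxymethylation of the enone followed by loss of ethanol, a γ-methylenation established for 4-en-3-ones with an angular methyl group, puts the exocyclic CH2 on C5 while the isolated neopentyl C2 ketone stays untouched; no stereocentre is formed.

Step 2
Reactants: 3 1β-methyl-5-methylenebicyclo[4.4.0]dec-6-ene-2,8-dione
Product: 4 5α-spiro-epoxide of 3
Conditions: mCPBA, CH2Cl2, 0 °C to rt
Reagents that add atoms: 3-chloroperbenzoic acid, OOC(=O)c1cccc(Cl)c1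
Why: Prilezhaev epoxidation takes the γ,δ-methylene, the only electron-rich alkene of the dienone (C6=C7 is deactivated by the C8 carbonyl), and oxygen arrives on the α face because the β face of C5 lies under the syn-axial C1 methyl group, which fixes C5 with oxygen α and CH2 β.

Step 3
Reactants: 4 5α-spiro-epoxide of 3
Product: 5 1β,5β-dimethylbicyclo[4.4.0]dec-6-ene-2β,5α,8β-triol
Conditions: LiAlH4, THF, 0 °C to rt
Reagents that add atoms: none
Why: Hydride reduction does three jobs: SN2 opening of the oxirane at its unhindered CH2 terminus gives the C5 methyl carbinol with the C5–O bond untouched (OH α, CH3 β), axial hydride attack anti to the C1 methyl gives the equatorial 2β-alcohol, and 1,2-reduction of the enone gives the allylic C8 alcohol, whose configuration is erased in step 4.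

Step 4
Reactants: 5 1β,5β-dimethylbicyclo[4.4.0]dec-6-ene-2β,5α,8β-triol
Product: 6 2β,5α-dihydroxy-1β,5β-dimethylbicyclo[4.4.0]dec-6-en-8-one
Conditions: MnO2, CH2Cl2, rt
Reagents that add atoms: none
Why: Allylic alcohol oxidation with MnO2 is selective for the secondary allylic C8 hydroxyl and leaves the saturated secondary C2 and the tertiary C5 hydroxyl alone, restoring the C6=C7–C8=O enone.

Step 5
Reactants: 6 2β,5α-dihydroxy-1β,5β-dimethylbicyclo[4.4.0]dec-6-en-8-one
Product: 7 5α-hydroxy-1β,5β-dimethyl-8-oxobicyclo[4.4.0]dec-6-en-2β-yl methanesulfonate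
Conditions: MsCl, pyridine, 0 °C
Reagents that add atoms: methanesulfonyl chloride, CS(Cl)(=O)=O
Why: O-Sulfonylation occurs only at the secondary C2 hydroxyl, the tertiary C5 hydroxyl being too hindered for MsCl in pyridine, and O–S bond formation leaves the equatorial 2β configuration unchanged.

Step 6
Reactants: 7 5α-hydroxy-1β,5β-dimethyl-8-oxobicyclo[4.4.0]dec-6-en-2β-yl methanesulfonate
Product: 8 1β,5β-dimethyl-8-oxo-5α-(triethylsilyloxy)bicyclo[4.4.0]dec-6-en-2β-yl methanesulfonate
Conditions: Et3SiOTf, 2,6-lutidine, CH2Cl2, −78 to 0 °C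
Reagents that add atoms: triethylsilyl trifluoromethanesulfonate, CC[Si](CC)(CC)OS(=O)(=O)C(F)(F)F
Why: Silylation with a silyl triflate and a hindered pyridine base is the standard way to cap a tertiary alcohol and tolerates both the mesylate and the enone.

Step 7
Reactants: 8 1β,5β-dimethyl-8-oxo-5α-(triethylsilyloxy)bicyclo[4.4.0]dec-6-en-2β-yl methanesulfonate
Product: 10 C8 dienyl triflate of 8, via potassium dienolate 9 (not isolated)
Conditions: KN(SiMe3)2, THF, −78 °C; then PhNTf2, −78 to 0 °C
Reagents that add atoms: N-phenylbis(trifluoromethanesulfonimide), O=S(=O)(N(c1ccccc1)S(=O)(=O)C(F)(F)F)C(F)(F)F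
Why: Kinetic enolisation and O-triflation are regiospecific because C9 is the only enolisable position (C1 and C5 are quaternary, C7 is vinylic), and the equatorial neopentyl mesylate has neither an anti-periplanar hydrogen nor a carbon nucleophile within reach, so it is a spectator as in routine ketone enolisations beside alkyl sulfonates.

Step 8
Reactants: 10 C8 dienyl triflate of 8; 11 isopropylzinc bromide
Product: 12 8-isopropyl-1β,5β-dimethyl-5α-(triethylsilyloxy)bicyclo[4.4.0]deca-6,8-dien-2β-yl methanesulfonate
Conditions: iPrZnBr, PdCl2(dppf) (5 mol %; dppf = 1,1'-bis(diphenylphosphino)ferrocene), THF, rt to 50 °C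
Reagents that add atoms: isopropylzinc bromide (11), CC(C)[Zn]Br
Why: Negishi coupling of the alkenyl triflate with a secondary alkylzinc reagent works with the wide-bite-angle dppf ligand, which favours reductive elimination over β-hydride elimination so that isopropyl and not n-propyl is transferred, and zerovalent palladium with an organozinc leaves the alkyl mesylate and the silyl ether alone.

Step 9
Reactants: 12 8-isopropyl-1β,5β-dimethyl-5α-(triethylsilyloxy)bicyclo[4.4.0]deca-6,8-dien-2β-yl methanesulfonate
Product: 14 9α-hydroxy-8β-isopropyl-1β,5β-dimethyl-5α-(triethylsilyloxy)bicyclo[4.4.0]dec-6-en-2β-yl methanesulfonate, via C9 alkyl-9-BBN borane 13 (not isolated)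
Conditions: 9-BBN, THF, rt to 50 °C; then NaBO3·4H2O, THF/H2O, rt
Reagents that add atoms: sodium perborate tetrahydrate (oxygen source), [Na+].[Na+].O[B-]1(O)OO[B-](O)(O)OO1
Why: Hydroboration–oxidation with bulky 9-BBN should take the accessible C8=C9 bond (boron to the unsubstituted C9) and leave C6=C7, whose C6 end sits between two quaternary carbons, and syn addition from the α face, opposite the pseudoaxial C1 methyl, sets C8 (H α, isopropyl β) and C9 (boron, then OH with retention, α) trans to each other.

Step 10
Reactants: 14 9α-hydroxy-8β-isopropyl-1β,5β-dimethyl-5α-(triethylsilyloxy)bicyclo[4.4.0]dec-6-en-2β-yl methanesulfonate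
Product: 15 8β-isopropyl-1β,5β-dimethyl-5α,9α-bis(triethylsilyloxy)bicyclo[4.4.0]dec-6-en-2β-yl methanesulfonate
Conditions: Et3SiOTf, 2,6-lutidine, CH2Cl2, −78 to 0 °C
Reagents that add atoms: triethylsilyl trifluoromethanesulfonate, CC[Si](CC)(CC)OS(=O)(=O)C(F)(F)F
Why: Silyl triflate silylation of the hindered secondary C9 alcohol gives the octalin with one kind of silyl group on both oxygens and the mesylate intact.

Step 11
Reactants: 15 8β-isopropyl-1β,5β-dimethyl-5α,9α-bis(triethylsilyloxy)bicyclo[4.4.0]dec-6-en-2β-yl methanesulfonate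
Product: 18 bis(triethylsilyl) ether of the (1E,6E)-cyclodecadienediol, via trans-decalin C7-borane C2-mesylate 16 (not isolated), via sodium C7-trimethoxyborate 17 (not isolated)
Conditions: BH3·THF, THF, 0 °C to rt; then MeOH, NaOMe, rt to 45 °C
Reagents that add atoms: none
Why: BH3 adds syn across C6=C7 from the α face (the β face lies under the axial methyl groups at C1 and C5) with boron on the less substituted C7, which gives the trans-fused decalin 16 with an equatorial C7–B bond; methoxide and methanol turn it into borate 17, in which the electrons of the C7–B bond flow into a new C6=C7 π bond, the C1–C6 σ bond is cut, its electrons build the C1=C2 π bond and mesylate is expelled from C2 in one seven-centre event. The reaction type is the boronate-induced Grob-type fragmentation known for hydroborated octalin sulfonates. No ring is closed: the medium ring already exists as the periphery of the bicycle and is uncovered when the shared bond is cut, which sidesteps a direct ten-membered cyclisation. No stereocentre is created; C5, C8 and C9 pass through unchanged while C1, C2, C6 and C7 become trigonal. The demand is E geometry at both new double bonds, and the chair–chair trans-decalin meets it because the equatorial C7–B and equatorial C2–O bonds each lie anti to C1–C6, an array that is copied into the two E alkenes. The hindered triethylsilyl ethers should survive methanolic methoxide, and any partial loss converges in step 12.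

Step 12
Reactants: 18 bis(triethylsilyl) ether of the (1E,6E)-cyclodecadienediol
Product: 19 (1E,6E)-8-isopropyl-1,5-dimethylcyclodeca-1,6-diene-5,9-diol
Conditions: Bu4NF, THF, rt
Reagents that add atoms: none
Why: Fluoride-driven Si–O cleavage removes both triethylsilyl groups under basic conditions that spare the acid-sensitive tertiary allylic alcohol and the 1,6-diene, so no transannular cyclisation is expected.

Step 13
Reactants: 19 (1E,6E)-8-isopropyl-1,5-dimethylcyclodeca-1,6-diene-5,9-diol; 20 4-acetoxybenzoyl chloride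
Product: 22 target CNP0277965.1, via C9 4-acetoxybenzoate 21 (not isolated)
Conditions: Et3N, DMAP, CH2Cl2, 0 °C to rt; then MeOH, K2CO3, rt
Reagents that add atoms: 4-acetoxybenzoyl chloride (20), CC(=O)Oc1ccc(cc1)C(Cl)=O
Why: DMAP-catalysed acylation esterifies the secondary C9 hydroxyl while the tertiary C5 hydroxyl is too hindered to react, and the following methanolysis removes only the activated aryl acetate, since the hindered alkyl benzoate is further deactivated once the phenoxide has formed; no stereocentre is touched.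

Compound list
1 | (R)-8a-methyl-3,4,8,8a-tetrahydronaphthalene-1,6(2H,7H)-dione (= 1β-methylbicyclo[4.4.0]dec-6-ene-2,8-dione) | C[C@@]12CCC(=O)C=C1CCCC2=O | starting material
2 | diethoxymethane | CCOCOCC | starting material
3 | 1β-methyl-5-methylenebicyclo[4.4.0]dec-6-ene-2,8-dione | C[C@]12C(=O)CCC(=C)C1=CC(=O)CC2 | intermediate
4 | 5α-spiro-epoxide of 3 (oxirane spiro at C5, oxygen α, CH2 β; C2 ketone and C6=C7–C8=O kept) | C[C@]12C(=O)CC[C@@]3(OC3)C1=CC(=O)CC2 | intermediate
5 | 1β,5β-dimethylbicyclo[4.4.0]dec-6-ene-2β,5α,8β-triol (8β epimer shown; C8 is re-oxidised in step 4) | C[C@]12[C@H](O)CC[C@@](C)(O)C1=C[C@H](O)CC2 | intermediate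
6 | 2β,5α-dihydroxy-1β,5β-dimethylbicyclo[4.4.0]dec-6-en-8-one | C[C@]12[C@H](O)CC[C@@](C)(O)C1=CC(=O)CC2 | intermediate
7 | 5α-hydroxy-1β,5β-dimethyl-8-oxobicyclo[4.4.0]dec-6-en-2β-yl methanesulfonate | C[C@]12[C@H](OS(C)(=O)=O)CC[C@@](C)(O)C1=CC(=O)CC2 | intermediate
8 | 1β,5β-dimethyl-8-oxo-5α-(triethylsilyloxy)bicyclo[4.4.0]dec-6-en-2β-yl methanesulfonate | C[C@]12[C@H](OS(C)(=O)=O)CC[C@@](C)(O[Si](CC)(CC)CC)C1=CC(=O)CC2 | intermediate
9 | potassium dienolate of 8 (C8–O−, C8=C9, C6=C7) | C[C@]12[C@H](OS(C)(=O)=O)CC[C@@](C)(O[Si](CC)(CC)CC)C1=CC([O-])=CC2.[K+] | intermediate (not isolated)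
10 | C8 dienyl triflate of 8: 1β,5β-dimethyl-5α-(triethylsilyloxy)-8-(trifluoromethanesulfonyloxy)bicyclo[4.4.0]deca-6,8-dien-2β-yl methanesulfonate | C[C@]12[C@H](OS(C)(=O)=O)CC[C@@](C)(O[Si](CC)(CC)CC)C1=CC(OS(=O)(=O)C(F)(F)F)=CC2 | intermediate
11 | isopropylzinc bromide | CC(C)[Zn]Br | starting material
12 | 8-isopropyl-1β,5β-dimethyl-5α-(triethylsilyloxy)bicyclo[4.4.0]deca-6,8-dien-2β-yl methanesulfonate | C[C@]12[C@H](OS(C)(=O)=O)CC[C@@](C)(O[Si](CC)(CC)CC)C1=CC(C(C)C)=CC2 | intermediate
13 | C9 alkyl-9-BBN borane: 9α-(9-borabicyclo[3.3.1]nonan-9-yl)-8β-isopropyl analogue of 14 | C[C@]12[C@H](OS(C)(=O)=O)CC[C@@](C)(O[Si](CC)(CC)CC)C1=C[C@H](C(C)C)[C@@H](B3C4CCCC3CCC4)C2 | intermediate (not isolated)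
14 | 9α-hydroxy-8β-isopropyl-1β,5β-dimethyl-5α-(triethylsilyloxy)bicyclo[4.4.0]dec-6-en-2β-yl methanesulfonate | C[C@]12[C@H](OS(C)(=O)=O)CC[C@@](C)(O[Si](CC)(CC)CC)C1=C[C@H](C(C)C)[C@@H](O)C2 | intermediate
15 | 8β-isopropyl-1β,5β-dimethyl-5α,9α-bis(triethylsilyloxy)bicyclo[4.4.0]dec-6-en-2β-yl methanesulfonate | C[C@]12[C@H](OS(C)(=O)=O)CC[C@@](C)(O[Si](CC)(CC)CC)C1=C[C@H](C(C)C)[C@@H](O[Si](CC)(CC)CC)C2 | intermediate
16 | trans-decalin C7-borane C2-mesylate: 7α-boranyl-6α-H-8β-isopropyl-1β,5β-dimethyl-5α,9α-bis(triethylsilyloxy)bicyclo[4.4.0]decan-2β-yl methanesulfonate | C[C@]12[C@H](OS(C)(=O)=O)CC[C@@](C)(O[Si](CC)(CC)CC)[C@@H]1[C@@H](B)[C@H](C(C)C)[C@@H](O[Si](CC)(CC)CC)C2 | intermediate (not isolated)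
17 | sodium C7-trimethoxyborate of 16 | [Na+].C[C@]12[C@H](OS(C)(=O)=O)CC[C@@](C)(O[Si](CC)(CC)CC)[C@@H]1[C@@H]([B-](OC)(OC)OC)[C@H](C(C)C)[C@@H](O[Si](CC)(CC)CC)C2 | intermediate (not isolated)
18 | bis(triethylsilyl) ether of the (1E,6E)-cyclodecadienediol: (1E,6E)-8-isopropyl-1,5-dimethyl-5,9-bis(triethylsilyloxy)cyclodeca-1,6-diene, C5, C8 and C9 as in the target | C/C1=C\CC[C@@](C)(O[Si](CC)(CC)CC)/C=C/[C@H](C(C)C)[C@@H](O[Si](CC)(CC)CC)C1 | intermediate
19 | (1E,6E)-8-isopropyl-1,5-dimethylcyclodeca-1,6-diene-5,9-diol, C5, C8 and C9 as in the target | C/C1=C\CC[C@@](C)(O)/C=C/[C@H](C(C)C)[C@@H](O)C1 | intermediate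
20 | 4-acetoxybenzoyl chloride | CC(=O)Oc1ccc(cc1)C(Cl)=O | starting material
21 | C9 4-acetoxybenzoate of 19 | C/C1=C\CC[C@@](C)(O)/C=C/[C@H](C(C)C)[C@@H](OC(=O)c2ccc(OC(C)=O)cc2)C1 | intermediate (not isolated)
22 | CNP0277965.1: C9 4-hydroxybenzoate of 19, (1E,6E; 5R,8S,9S in the route numbering) | C/C1=C\CC[C@@](C)(O)/C=C/[C@H](C(C)C)[C@@H](OC(=O)c2ccc(O)cc2)C1 | target

Total step count: 13. Longest linear sequence: 13 steps (1 to 22); compounds 2, 11 and 20 are commercial and enter directly.

Steps most likely to fail

1. Step 11. The hydroboration at C6=C7, which lies between the quaternary C1 and C5, may be slow or not fully α-selective. In the one-flask protocol every borane isomer meets the base at once, and only the trans-fused isomer with equatorial C7–B can give the E,E-diene. The fallback separates the two events. It sets out from 15: BH3·THF followed by pinacol should give the air-stable trans-decalin C7 pinacol boronate F1 with the mesylate intact, and the 7α,6α-H isomer is purified by chromatography. NaOMe in MeOH/THF then forms its alkoxyborate and fragments it, and the route is rejoined at 18.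

2. Step 9. Mono-hydroboration of the conjugated diene may lose site selectivity, with boron adding at C7 of the C6=C7 bond or to both alkenes. The fallback stops resisting the second addition and moves the C9–O bond formation behind the ring expansion. It sets out from 12: excess BH3·THF should hydroborate both trisubstituted alkenes from the α face to the C7,C9-bis(borane) F2. NaOMe/MeOH fragments only the C7 borate, because the C9–B bond has no leaving group aligned through C1–C10, and gives the ring-expanded C9 dimethyl boronate F3. NaOH/H2O2 oxidises the C9–B bond with retention to the C9 alcohol C5 silyl ether F4, and Bu4NF then returns the route at 19.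

3. Step 2. Face selectivity of the epoxidation at the exocyclic methylene may be insufficient with the small peracid, giving the C5 epimer, and slow oxidation at the C2 ketone could compete. The fallback replaces epoxidation by dihydroxylation and deoxygenation. It sets out from 3: OsO4 (cat.) with N-methylmorpholine N-oxide, a bulkier oxidant that responds more strongly to the syn-axial C1 methyl, should give the 5α-hydroxy-5β-hydroxymethyl enedione F5. TsCl in pyridine converts the primary hydroxyl into the tosylate F6. LiAlH4 then removes the tosylate (through epoxide 4 formed in the flask or by direct displacement) and reduces both carbonyl groups, returning the route at 5.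

Further compounds
F1 | step 11 | trans-decalin C7 pinacol boronate C2-mesylate (7α-Bpin analogue of 16) | C[C@]12[C@H](OS(C)(=O)=O)CC[C@@](C)(O[Si](CC)(CC)CC)[C@@H]1[C@@H](B3OC(C)(C)C(C)(C)O3)[C@H](C(C)C)[C@@H](O[Si](CC)(CC)CC)C2
F2 | step 9 | trans-decalin 7α,9α-bis(borane) C2-mesylate with 5α-triethylsilyloxy and 8β-isopropyl groups | C[C@]12[C@H](OS(C)(=O)=O)CC[C@@](C)(O[Si](CC)(CC)CC)[C@@H]1[C@@H](B)[C@H](C(C)C)[C@@H](B)C2
F3 | step 9 | (1E,6E)-cyclodecadiene C9 dimethyl boronate with C5 triethylsilyl ether | C/C1=C\CC[C@@](C)(O[Si](CC)(CC)CC)/C=C/[C@H](C(C)C)[C@@H](B(OC)OC)C1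
F4 | step 9 | (1E,6E)-8-isopropyl-1,5-dimethyl-5-(triethylsilyloxy)cyclodeca-1,6-dien-9-ol | C/C1=C\CC[C@@](C)(O[Si](CC)(CC)CC)/C=C/[C@H](C(C)C)[C@@H](O)C1
F5 | step 2 | 5α-hydroxy-5β-(hydroxymethyl)-1β-methylbicyclo[4.4.0]dec-6-ene-2,8-dione | C[C@]12C(=O)CC[C@@](CO)(O)C1=CC(=O)CC2
F6 | step 2 | primary p-toluenesulfonate of F5 | C[C@]12C(=O)CC[C@@](COS(=O)(=O)c3ccc(C)cc3)(O)C1=CC(=O)CC2
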